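**Retrosynthetic overview**

1. Rings: A is the phenol ring whose aryloxy carbon is para to its CH2; B is the meta-phenylene on the ring A oxygen; C is the para-phenylene; D is the phenol ring with OH para to its CH2. The route rests on the bond from the ring A oxygen to the ring B carbon: ring B is a bare meta-phenylene with nothing to activate SNAr, so this ether is treated as an aryl benzoate that has lost its carbonyl carbon.
2. Target ⇐ its di-O-methyl ether (BBr3) ⇐ 21-membered macrolactone, the ring B benzoate of the ring A phenol (nickel-catalysed loss of CO, 21 to 20 ring atoms).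
3. Macrolactone ⇐ seco hydroxy acid (carbodiimide macrolactonisation) ⇐ one hydrogenation of a bis-stilbene benzyl ether acid, which saturates both two-carbon bridges and frees the ring A phenol.
4. Bis-stilbene ⇐ Wittig (ring C aldehyde + ring B ylide) ⇐ SNAr (ring D phenol + 4-fluorobenzaldehyde) ⇐ Wittig (ring A ylide + isovanillin).
5. Ring order: the four benzene rings are bought; the 21-membered lactone ring is closed first (step 7) and then contracted to the 20-membered bis-ether ring (step 8).

Key step: step 8

Remark: both Wittig steps should give E/Z mixtures at the stilbene bonds; they are carried on as mixtures because step 6 saturates both bonds, and the SMILES of 4, 6, 9 and 10 are written without alkene geometry.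
Remark: the ring A building block is taken as the catalogue compound 4-(benzyloxy)-3-methoxybenzyl alcohol (O-benzyl vanillyl alcohol).

**Route**

Step 1
Reactants: 1 4-(benzyloxy)-3-methoxybenzyl alcohol
Product: 2 [4-(benzyloxy)-3-methoxybenzyl]triphenylphosphonium bromide
Conditions: PPh3·HBr, MeCN, reflux
Reagents that add atoms: triphenylphosphine hydrobromide, c1ccc(cc1)[PH+](c1ccccc1)c1ccccc1.[Br-]
Why: The acid should ionise the electron-rich para-alkoxybenzyl alcohol to a stabilised benzylic cation that triphenylphosphine traps (SN1-type phosphonium salt formation from a benzylic alcohol), under conditions too mild to cleave the aryl benzyl ether.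

Step 2
Reactants: 2 [4-(benzyloxy)-3-methoxybenzyl]triphenylphosphonium bromide; 3 isovanillin (3-hydroxy-4-methoxybenzaldehyde)
Product: 4 5-{2-[4-(benzyloxy)-3-methoxyphenyl]ethenyl}-2-methoxyphenol (E/Z mixture)
Conditions: KOtBu (2.3 equiv), THF, 0 °C to rt; then 1 M aq HCl
Reagents that add atoms: none
Why: Wittig olefination with a semi-stabilised benzylic ylide; one equivalent of base is spent on the phenol, whose phenoxide is meta to the formyl group and not conjugated with it, so the aldehyde should stay electrophilic.

Step 3
Reactants: 4 5-{2-[4-(benzyloxy)-3-methoxyphenyl]ethenyl}-2-methoxyphenol; 5 4-fluorobenzaldehyde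
Product: 6 4-(5-{2-[4-(benzyloxy)-3-methoxyphenyl]ethenyl}-2-methoxyphenoxy)benzaldehyde (E/Z mixture)
Conditions: K2CO3, DMF, 130 °C, N2
Reagents that add atoms: none
Why: Nucleophilic aromatic substitution (SNAr) of the fluoride activated by the para-formyl group by the potassium phenoxide of 4, which forms the ring D oxygen to ring C bond and leaves the benzyl ether and the stilbene untouched.

Step 4
Reactants: 7 methyl 3-(bromomethyl)benzoate
Product: 8 [3-(methoxycarbonyl)benzyl]triphenylphosphonium bromide
Conditions: PPh3, toluene, reflux
Reagents that add atoms: triphenylphosphine, c1ccc(cc1)P(c1ccccc1)c1ccccc1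
Why: SN2 quaternisation of triphenylphosphine by a primary benzylic bromide, with the salt expected to precipitate from toluene.

Step 5
Reactants: 6 4-(5-{2-[4-(benzyloxy)-3-methoxyphenyl]ethenyl}-2-methoxyphenoxy)benzaldehyde; 8 [3-(methoxycarbonyl)benzyl]triphenylphosphonium bromide
Product: 10 3-{2-[4-(5-{2-[4-(benzyloxy)-3-methoxyphenyl]ethenyl}-2-methoxyphenoxy)phenyl]ethenyl}benzoic acid (bis-stilbene acid; E/Z mixture), via bis-stilbene methyl ester 9 (not isolated)
Conditions: NaOMe, THF/MeOH, 0 °C to rt; then 2 M aq NaOH, 50 °C; then 1 M aq HCl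
Reagents that add atoms: sodium hydroxide, [Na+].[OH-]
Why: Wittig olefination with the ester-bearing semi-stabilised ylide (NaOMe cannot scramble a methyl ester), followed in the same flask by saponification of the methyl ester, which should also allow removal of Ph3PO by acid–base extraction.

Step 6
Reactants: 10 3-{2-[4-(5-{2-[4-(benzyloxy)-3-methoxyphenyl]ethenyl}-2-methoxyphenoxy)phenyl]ethenyl}benzoic acid
Product: 11 3-{2-[4-(5-{2-[4-hydroxy-3-methoxyphenyl]ethyl}-2-methoxyphenoxy)phenyl]ethyl}benzoic acid (seco hydroxy acid)
Conditions: H2 (1 atm), 10% Pd/C, EtOAc/MeOH, rt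
Reagents that add atoms: none
Why: Heterogeneous catalytic hydrogenation should saturate both stilbene double bonds (so their geometry is irrelevant) and hydrogenolyse the benzyl ether in one operation, while the diaryl ether, the methyl ethers and the acid are inert.

Step 7
Reactants: 11 3-{2-[4-(5-{2-[4-hydroxy-3-methoxyphenyl]ethyl}-2-methoxyphenoxy)phenyl]ethyl}benzoic acid
Product: 12 21-membered macrolactone (ring B benzoate of the ring A phenol; methoxy groups on rings A and D)
Conditions: DCC, DMAP, DMAP·HCl, CHCl3, reflux, slow syringe-pump addition of 11 (high dilution)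
Reagents that add atoms: none
Why: Steglich-type (Keck) macrolactonisation: the O-acylisourea is relayed through the N-acylpyridinium ion to the phenol, DMAP·HCl should suppress N-acylurea formation, and the two flexible ethylene bridges should let the 21-membered ring close with little strain.

Step 8
Reactants: 12 21-membered macrolactone
Product: 13 di-O-methyl ether of the target (20-membered macrocyclic bis-diaryl ether)
Conditions: Ni(cod)2 (20 mol%), 3,4-bis(dicyclohexylphosphino)thiophene (dcypt, 40 mol%), K3PO4 (1.5 equiv), toluene (0.02 M), 150 °C, sealed tube, argon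
Reagents that add atoms: none
Why: Proposed new method: zerovalent nickel carrying the electron-rich chelating bisphosphine dcypt should insert into the acyl–oxygen bond of the aryl benzoate to give an acyl(aryloxo) complex of divalent nickel, the ring B aryl group should then migrate to nickel with loss of CO, and carbon–oxygen reductive elimination should join the ring A oxygen to ring B and return zerovalent nickel. The closest known reaction type is the nickel- or palladium/dcypt-catalysed decarbonylative etherification of open-chain aryl esters of azine- and arenecarboxylic acids to diaryl ethers, while oxidative addition and CO loss of plain phenyl benzoates are established in decarbonylative cross-couplings; new here are the non-heteroaromatic benzoate as ether precursor and the macrocyclic setting. The 20-membered ring is formed by ring contraction, that is by extrusion of one atom from the 21-membered lactone through a 21-membered nickelacycle in which nickel has taken the place of the carbonyl carbon, so no bimolecular event and no high dilution are needed. No stereocentre is formed. The step needs cleavage of the acyl–oxygen bond in preference to the aryl–oxygen bonds of the two methyl ethers and of the ring C to ring D ether, and ether formation in preference to reduction or ester exchange: 12 holds a single ester and no hydride source, the chelating ligand favours reductive elimination, and the ring keeps the aryloxide tethered next to the arylnickel centre so that it cannot diffuse away before the carbon–oxygen bond forms.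

Step 9
Reactants: 13 di-O-methyl ether of the target
Product: 14 CNP0329842.0 (target bis-phenol)
Conditions: BBr3, CH2Cl2, −78 °C to rt; then H2O
Reagents that add atoms: none
Why: Lewis-acid cleavage of aryl methyl ethers, in which bromide attacks the methyl carbon of each boron-complexed ether by SN2; the two diaryl ether bonds offer no sp3 carbon and should survive.

**Compound list**

1 | 4-(benzyloxy)-3-methoxybenzyl alcohol | COc1cc(CO)ccc1OCc1ccccc1 | starting material
2 | [4-(benzyloxy)-3-methoxybenzyl]triphenylphosphonium bromide | COc1cc(C[P+](c2ccccc2)(c2ccccc2)c2ccccc2)ccc1OCc1ccccc1.[Br-] | intermediate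
3 | isovanillin (3-hydroxy-4-methoxybenzaldehyde) | COc1ccc(C=O)cc1O | starting material
4 | 5-{2-[4-(benzyloxy)-3-methoxyphenyl]ethenyl}-2-methoxyphenol (E/Z mixture) | COc1cc(C=Cc2ccc(OC)c(O)c2)ccc1OCc1ccccc1 | intermediate
5 | 4-fluorobenzaldehyde | O=Cc1ccc(F)cc1 | starting material
6 | 4-(5-{2-[4-(benzyloxy)-3-methoxyphenyl]ethenyl}-2-methoxyphenoxy)benzaldehyde (E/Z mixture) | COc1cc(C=Cc2ccc(OC)c(Oc3ccc(C=O)cc3)c2)ccc1OCc1ccccc1 | intermediate
7 | methyl 3-(bromomethyl)benzoate | COC(=O)c1cccc(CBr)c1 | starting material
8 | [3-(methoxycarbonyl)benzyl]triphenylphosphonium bromide | COC(=O)c1cccc(C[P+](c2ccccc2)(c2ccccc2)c2ccccc2)c1.[Br-] | intermediate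
9 | methyl 3-{2-[4-(5-{2-[4-(benzyloxy)-3-methoxyphenyl]ethenyl}-2-methoxyphenoxy)phenyl]ethenyl}benzoate (E/Z mixture at both double bonds; not isolated) | COC(=O)c1cccc(C=Cc2ccc(Oc3cc(C=Cc4ccc(OCc5ccccc5)c(OC)c4)ccc3OC)cc2)c1 | intermediate
10 | 3-{2-[4-(5-{2-[4-(benzyloxy)-3-methoxyphenyl]ethenyl}-2-methoxyphenoxy)phenyl]ethenyl}benzoic acid (E/Z mixture at both double bonds) | OC(=O)c1cccc(C=Cc2ccc(Oc3cc(C=Cc4ccc(OCc5ccccc5)c(OC)c4)ccc3OC)cc2)c1 | intermediate
11 | 3-{2-[4-(5-{2-[4-hydroxy-3-methoxyphenyl]ethyl}-2-methoxyphenoxy)phenyl]ethyl}benzoic acid | OC(=O)c1cccc(CCc2ccc(Oc3cc(CCc4ccc(O)c(OC)c4)ccc3OC)cc2)c1 | intermediate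
12 | 21-membered macrolactone: ring B benzoate of the ring A phenol, methoxy groups on rings A and D | COc1cc2ccc1OC(=O)c1cccc(c1)CCc1ccc(cc1)Oc1cc(ccc1OC)CC2 | intermediate
13 | di-O-methyl ether of the target (20-membered macrocyclic bis-diaryl ether) | COc1cc2ccc1Oc1cccc(c1)CCc1ccc(cc1)Oc1cc(ccc1OC)CC2 | intermediate
14 | CNP0329842.0 | Oc1cc2ccc1Oc1cccc(c1)CCc1ccc(cc1)Oc1cc(ccc1O)CC2 | target

**Step count and risks**

Total step count: 9. Longest linear sequence: 8 steps (steps 1, 2, 3, 5, 6, 7, 8 and 9; step 4 is a one-step branch that makes the ring B phosphonium salt).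

Steps most likely to fail:

1. Step 8 (proposed new method). Carbon–oxygen reductive elimination from an unactivated arylnickel aryloxide may be too slow. The catalyst may then be poisoned by the CO it releases, the aryl–nickel bond may be protonated with ring opening, or the aryloxide may exchange between nickel centres and give oligomers. Switching to Pd(OAc)2/dcypt or sweeping out CO would change only the conditions. The fallback uses known chemistry, sets out from aldehyde 6 and comes back at 13.
   - Wittig olefination of 6 with commercial (3-bromobenzyl)triphenylphosphonium bromide (KOtBu, THF) should give 1-(benzyloxy)-4-[2-(3-{4-[2-(3-bromophenyl)ethenyl]phenoxy}-4-methoxyphenyl)ethenyl]-2-methoxybenzene F1.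
   - Diimide reduction (TsNHNH2, NaOAc, DME/H2O, reflux) should saturate both double bonds without touching the carbon–bromine bond or the benzyl ether and give 1-(benzyloxy)-4-[2-(3-{4-[2-(3-bromophenyl)ethyl]phenoxy}-4-methoxyphenyl)ethyl]-2-methoxybenzene F2.
   - BCl3 with pentamethylbenzene as cation scavenger (CH2Cl2, −78 °C) should remove the benzyl group in the presence of the methyl ethers and give 4-[2-(3-{4-[2-(3-bromophenyl)ethyl]phenoxy}-4-methoxyphenyl)ethyl]-2-methoxyphenol F3.
   - Intramolecular Ullmann etherification (CuI, N,N-dimethylglycine, Cs2CO3, 1,4-dioxane, 100 °C, high dilution) should join the ring A oxygen to ring B and give 13, from which step 9 follows unchanged.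

2. Step 7. Intermolecular esterification may outrun ring closure, and the hindered ortho-methoxyphenol may acylate slowly enough for the activated acid to rearrange to the N-acylurea. The fallback activates the acid before the phenol is unmasked; it sets out from 10 and comes back at 12.
   - Esterification of 10 with pentafluorophenol (DCC, CH2Cl2) should give pentafluorophenyl 3-{2-[4-(5-{2-[4-(benzyloxy)-3-methoxyphenyl]ethenyl}-2-methoxyphenoxy)phenyl]ethenyl}benzoate F4.
   - Hydrogenation in a non-nucleophilic solvent (H2, 10% Pd/C, EtOAc) should saturate both double bonds and remove the benzyl group while sparing the active ester, giving pentafluorophenyl 3-{2-[4-(5-{2-[4-hydroxy-3-methoxyphenyl]ethyl}-2-methoxyphenoxy)phenyl]ethyl}benzoate F5.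
   - Slow addition of F5 to Cs2CO3 in MeCN at 60 °C (high dilution) should let the caesium phenoxide displace pentafluorophenoxide within the molecule and give macrolactone 12.

3. Step 2. The potassium phenoxide of isovanillin may precipitate or react sluggishly, so that olefination stops short and the ylide decays. The fallback removes the free phenol before the Wittig step by changing the order of bond formation; it sets out from 3 (with 2) and comes back at 6.
   - SNAr of 3 with 4-fluorobenzonitrile (K2CO3, DMF, 120 °C) should give 4-(5-formyl-2-methoxyphenoxy)benzonitrile F6.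
   - Wittig olefination of F6 with 2 (KOtBu, THF) should give 4-(5-{2-[4-(benzyloxy)-3-methoxyphenyl]ethenyl}-2-methoxyphenoxy)benzonitrile F7.
   - Partial reduction of the nitrile (iBu2AlH, toluene, −78 °C; then aq HCl) should give aldehyde 6, and the route resumes at step 5.

Further compounds

F1 | step 8 | 1-(benzyloxy)-4-[2-(3-{4-[2-(3-bromophenyl)ethenyl]phenoxy}-4-methoxyphenyl)ethenyl]-2-methoxybenzene (E/Z mixture) | COc1cc(C=Cc2ccc(OC)c(Oc3ccc(C=Cc4cccc(Br)c4)cc3)c2)ccc1OCc1ccccc1
F2 | step 8 | 1-(benzyloxy)-4-[2-(3-{4-[2-(3-bromophenyl)ethyl]phenoxy}-4-methoxyphenyl)ethyl]-2-methoxybenzene | COc1cc(CCc2ccc(OC)c(Oc3ccc(CCc4cccc(Br)c4)cc3)c2)ccc1OCc1ccccc1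
F3 | step 8 | 4-[2-(3-{4-[2-(3-bromophenyl)ethyl]phenoxy}-4-methoxyphenyl)ethyl]-2-methoxyphenol | COc1cc(CCc2ccc(OC)c(Oc3ccc(CCc4cccc(Br)c4)cc3)c2)ccc1O
F4 | step 7 | pentafluorophenyl 3-{2-[4-(5-{2-[4-(benzyloxy)-3-methoxyphenyl]ethenyl}-2-methoxyphenoxy)phenyl]ethenyl}benzoate (E/Z mixture) | O=C(Oc1c(F)c(F)c(F)c(F)c1F)c1cccc(C=Cc2ccc(Oc3cc(C=Cc4ccc(OCc5ccccc5)c(OC)c4)ccc3OC)cc2)c1
F5 | step 7 | pentafluorophenyl 3-{2-[4-(5-{2-[4-hydroxy-3-methoxyphenyl]ethyl}-2-methoxyphenoxy)phenyl]ethyl}benzoate | O=C(Oc1c(F)c(F)c(F)c(F)c1F)c1cccc(CCc2ccc(Oc3cc(CCc4ccc(O)c(OC)c4)ccc3OC)cc2)c1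
F6 | step 2 | 4-(5-formyl-2-methoxyphenoxy)benzonitrile | COc1ccc(C=O)cc1Oc1ccc(C#N)cc1
F7 | step 2 | 4-(5-{2-[4-(benzyloxy)-3-methoxyphenyl]ethenyl}-2-methoxyphenoxy)benzonitrile (E/Z mixture) | COc1cc(C=Cc2ccc(OC)c(Oc3ccc(C#N)cc3)c2)ccc1OCc1ccccc1
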